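Cuts: first the acetyl group and the phenol protecting groups, back to the C2-symmetric (3S,5S)-3,5-diol; then aryl–C1 and aryl–C7; last C2–C3 and C5–C6.
Feature: C3–C4–C5 with O3 and O5 is propane-1,3-diol, and a C2 axis through C4 relates the two halves of the parent diol, so one catalyst can run the same event at both ends.
Forward: double allylation joins C2–C3 and C5–C6. Acetonide formation, ozonolysis/reduction (both terminal CH2 carbons are lost) and iodination follow, and a double aryl Grignard coupling attaches both guaiacyl rings.
No ring of the target is built. Both arenes are bought as 4-bromo-2-methoxyphenol, and the only ring made is a temporary 1,3-dioxane.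
Stereochemistry: C3 and C5 are both set by the chiral bisphosphine on iridium in step 1 and are not touched afterwards.
The two hydroxyls of the diol are homotopic, so monoacetylation through a cyclic orthoacetate can give only one compound, and any acyl migration is degenerate.

Key step: step 1

Assumption: (S)-Cl,MeO-BIPHEP is taken as the ligand antipode that gives the (S,S)-diol, by analogy with the sense of induction of this catalyst family. If a trial run shows the opposite sense, the equally available (R)-ligand is used and nothing else changes.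

Step 1
Reactants: 1 propane-1,3-diol; 2 allyl acetate
Product: 6 (4S,6S)-nona-1,8-diene-4,6-diol, via 3-hydroxypropanal 3 (not isolated), via (3S)-hex-5-ene-1,3-diol 4 (not isolated), via (3S)-3-hydroxyhex-5-enal 5 (not isolated)
Conditions: [Ir(cod)Cl]2 (5 mol %), (S)-Cl,MeO-BIPHEP (10 mol %), 4-Cl-3-NO2-C6H3CO2H (20 mol %), Cs2CO3 (40 mol %), 2 (10 equiv), 1,4-dioxane, 90 °C, sealed tube
Reagents that add atoms: none
Why: The catalyst assembled in the flask, a cyclometallated π-allyliridium(III) C,O-benzoate carrying the bisphosphine, exchanges with a primary hydroxyl of 1 to give an iridium alkoxide that loses a β-hydride and forms 3; base deprotonates the iridium hydride and the resulting iridium(I) ionises 2 back to the π-allyl complex, so no external oxidant or reductant is needed. The σ-allyl form then adds to the coordinated aldehyde through a closed six-membered chair transition state to make C2–C3, and the same cycle on the remaining CH2OH of 4 (through 5) makes C5–C6; this is the known two-directional variant, established for 1,3-diols, of the transfer-hydrogenative carbonyl allylation from the alcohol oxidation level (Krische allylation). No ring is closed. Each new stereocentre (C4 and C6 of 6, later C3 and C5 of the target) is controlled by the chiral bisphosphine, which selects the aldehyde face in the chair and overrides the weak 1,3-bias of the carbinol already present in 5. The step needs dehydrogenation of primary carbinols only and one aldehyde at a time: 1 offers two homotopic CH2OH groups, the secondary homoallylic alkoxide blocks the free coordination site with its own olefin and so resists β-hydride elimination, and malondialdehyde never arises. The minor enantiomer of 4 is carried mainly into the meso diastereomer, which chromatography removes, so the enantiopurity of 6 should exceed that of a single addition (Horeau-type amplification).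

Step 2
Reactants: 6 (4S,6S)-nona-1,8-diene-4,6-diol
Product: 7 (4S,6S)-2,2-dimethyl-4,6-di(prop-2-en-1-yl)-1,3-dioxane
Conditions: Me2C(OMe)2, PPTS (cat.), CH2Cl2, rt
Reagents that add atoms: 2,2-dimethoxypropane, COC(C)(C)OC
Why: Acid-catalysed transketalisation ties both carbinols into an isopropylidene ketal that should survive ozone, the iodination and the Grignard coupling, and no C–O bond at a stereocentre is broken.

Step 3
Reactants: 7 (4S,6S)-2,2-dimethyl-4,6-di(prop-2-en-1-yl)-1,3-dioxane
Product: 9 2,2'-[(4S,6S)-2,2-dimethyl-1,3-dioxane-4,6-diyl]di(ethan-1-ol), via acetonide dialdehyde 8 (not isolated)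
Conditions: O3, CH2Cl2/MeOH, −78 °C; then NaBH4, −78 °C → rt
Reagents that add atoms: ozone, [O-][O+]=O
Why: Ozonolysis with reductive borohydride work-up excises the surplus terminal carbon of each allyl group and reduces the peroxidic products through 8 directly to the primary alcohols, so the elimination-prone β-alkoxy aldehyde is never handled.

Step 4
Reactants: 9 2,2'-[(4S,6S)-2,2-dimethyl-1,3-dioxane-4,6-diyl]di(ethan-1-ol)
Product: 10 (4R,6R)-4,6-bis(2-iodoethyl)-2,2-dimethyl-1,3-dioxane
Conditions: I2, PPh3, imidazole, CH2Cl2, 0 °C → rt
Reagents that add atoms: iodine, II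
Why: Appel-type iodination (Garegg–Samuelsson conditions) displaces each primary alkoxyphosphonium by iodide in an SN2 step while imidazole buffers the medium and spares the ketal; the descriptors change only because CH2I outranks the ring carbon.

Step 5
Reactants: 11 4-bromo-2-methoxyphenol
Product: 12 1-(benzyloxy)-4-bromo-2-methoxybenzene
Conditions: BnBr, K2CO3, DMF, rt
Reagents that add atoms: benzyl bromide, BrCc1ccccc1
Why: Williamson etherification of the phenoxide installs a group that tolerates magnesium, copper and aqueous acid and can be removed at the end under neutral conditions that leave an acetate alone.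

Step 6
Reactants: 10 (4R,6R)-4,6-bis(2-iodoethyl)-2,2-dimethyl-1,3-dioxane; 12 1-(benzyloxy)-4-bromo-2-methoxybenzene
Product: 14 (4S,6S)-4,6-bis{2-[4-(benzyloxy)-3-methoxyphenyl]ethyl}-2,2-dimethyl-1,3-dioxane, via aryl Grignard reagent 13 (not isolated)
Conditions: 12 (4 equiv), Mg, THF, 40 °C; then 10, Li2CuCl4 (10 mol %), NMP, THF, 0 °C → rt
Reagents that add atoms: magnesium, [Mg] (stays in 13 only, not in 14)
Why: Kochi-type copper-catalysed sp2–sp3 cross-coupling of an aryl Grignard reagent with an unhindered primary iodide forms aryl–C1 and aryl–C7 by SN2-like attack of the arylcuprate two carbons away from the stereocentres, which stay untouched.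

Step 7
Reactants: 14 (4S,6S)-4,6-bis{2-[4-(benzyloxy)-3-methoxyphenyl]ethyl}-2,2-dimethyl-1,3-dioxane
Product: 15 (3S,5S)-1,7-bis[4-(benzyloxy)-3-methoxyphenyl]heptane-3,5-diol
Conditions: 2 M aq HCl, THF, rt
Reagents that add atoms: none
Why: Acid hydrolysis of the isopropylidene ketal should be easy because the acetonide of an anti-1,3-diol is a strained twist-boat, and benzyl aryl ethers are inert to dilute acid.

Step 8
Reactants: 15 (3S,5S)-1,7-bis[4-(benzyloxy)-3-methoxyphenyl]heptane-3,5-diol
Product: 17 (3S,5S)-1,7-bis[4-(benzyloxy)-3-methoxyphenyl]-5-hydroxyheptan-3-yl acetate, via cyclic orthoacetate 16 (not isolated)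
Conditions: MeC(OMe)3, PPTS (cat.), CH2Cl2, rt; concentrate; then AcOH/H2O (4:1), rt
Reagents that add atoms: trimethyl orthoacetate, COC(C)(OC)OC; water, O
Why: Orthoester exchange followed by acid hydrolysis through the 1,3-dioxan-2-ylium ion and its hemiorthoester can deliver only one acetate per molecule, and since the hydroxyls of 15 are homotopic either mode of ring opening gives the same 17.

Step 9
Reactants: 17 (3S,5S)-1,7-bis[4-(benzyloxy)-3-methoxyphenyl]-5-hydroxyheptan-3-yl acetate
Product: 18 (3S,5S)-5-hydroxy-1,7-bis(4-hydroxy-3-methoxyphenyl)heptan-3-yl acetate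
Conditions: H2 (1 atm), 10% Pd/C, EtOAc, rt
Reagents that add atoms: none
Why: Catalytic hydrogenolysis cleaves both benzyl aryl ethers under neutral conditions in which the acetate, the non-benzylic secondary alcohol and both stereocentres should persist.

Compound list
1 | propane-1,3-diol | OCCCO | starting material
2 | allyl acetate (prop-2-en-1-yl acetate) | C=CCOC(C)=O | starting material
3 | 3-hydroxypropanal | OCCC=O | intermediate
4 | (3S)-hex-5-ene-1,3-diol | C=CC[C@H](O)CCO | intermediate
5 | (3S)-3-hydroxyhex-5-enal | C=CC[C@H](O)CC=O | intermediate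
6 | (4S,6S)-nona-1,8-diene-4,6-diol (anti, C2-symmetric) | C=CC[C@H](O)C[C@H](CC=C)O | intermediate
7 | (4S,6S)-2,2-dimethyl-4,6-di(prop-2-en-1-yl)-1,3-dioxane (acetonide of 6) | C=CC[C@H]1C[C@H](CC=C)OC(C)(C)O1 | intermediate
8 | 2,2'-[(4R,6R)-2,2-dimethyl-1,3-dioxane-4,6-diyl]diacetaldehyde (spatial arrangement as in 7; descriptors change by CIP ranking only) | O=CC[C@H]1C[C@H](CC=O)OC(C)(C)O1 | intermediate
9 | 2,2'-[(4S,6S)-2,2-dimethyl-1,3-dioxane-4,6-diyl]di(ethan-1-ol) | OCC[C@H]1C[C@H](CCO)OC(C)(C)O1 | intermediate
10 | (4R,6R)-4,6-bis(2-iodoethyl)-2,2-dimethyl-1,3-dioxane (spatial arrangement as in 7; descriptors change by CIP ranking only) | ICC[C@H]1C[C@H](CCI)OC(C)(C)O1 | intermediate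
11 | 4-bromo-2-methoxyphenol | COc1cc(Br)ccc1O | starting material
12 | 1-(benzyloxy)-4-bromo-2-methoxybenzene | COc1cc(Br)ccc1OCc1ccccc1 | intermediate
13 | [4-(benzyloxy)-3-methoxyphenyl]magnesium bromide | COc1cc([Mg]Br)ccc1OCc1ccccc1 | intermediate
14 | (4S,6S)-4,6-bis{2-[4-(benzyloxy)-3-methoxyphenyl]ethyl}-2,2-dimethyl-1,3-dioxane | COc1cc(CC[C@H]2C[C@H](CCc3ccc(OCc4ccccc4)c(OC)c3)OC(C)(C)O2)ccc1OCc1ccccc1 | intermediate
15 | (3S,5S)-1,7-bis[4-(benzyloxy)-3-methoxyphenyl]heptane-3,5-diol | COc1cc(CC[C@H](O)C[C@H](CCc2ccc(OCc3ccccc3)c(OC)c2)O)ccc1OCc1ccccc1 | intermediate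
16 | (4S,6S)-4,6-bis{2-[4-(benzyloxy)-3-methoxyphenyl]ethyl}-2-methoxy-2-methyl-1,3-dioxane (orthoester carbon not stereogenic because the diol is C2-symmetric) | COc1cc(CC[C@H]2C[C@H](CCc3ccc(OCc4ccccc4)c(OC)c3)OC(C)(OC)O2)ccc1OCc1ccccc1 | intermediate
17 | (3S,5S)-1,7-bis[4-(benzyloxy)-3-methoxyphenyl]-5-hydroxyheptan-3-yl acetate | COc1cc(CC[C@H](O)C[C@H](CCc2ccc(OCc3ccccc3)c(OC)c2)OC(C)=O)ccc1OCc1ccccc1 | intermediate
18 | (3S,5S)-5-hydroxy-1,7-bis(4-hydroxy-3-methoxyphenyl)heptan-3-yl acetate (CNP0293159.1) | COc1cc(CC[C@H](O)C[C@H](CCc2ccc(O)c(OC)c2)OC(C)=O)ccc1O | target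

Total step count: 9. Longest linear sequence: 8 (steps 1–4 and 6–9, from propane-1,3-diol); the aryl branch adds step 5.

Steps most likely to fail

Step 6.
- Risk: the second coupling may lag behind the first while the primary iodide is lost to reduction, dehydrohalogenation or halogen–metal exchange, and the Grignard reagent is lost to homocoupling.
- Fallback: it sets out from 7 and comes back at 14, and it makes the aryl–carbon bonds by carbonyl addition instead of substitution. Ozonolysis of 7 is worked up with Me2S so that dialdehyde 8 is isolated. Grignard reagent 13 (THF, −78 °C) adds to both formyl groups to give the bis(benzylic alcohol) F1, a mixture of epimers at the two new carbinol carbons that is of no consequence. Ac2O/pyridine/DMAP converts it into the bis(benzylic acetate) F2. Hydrogenolysis (H2, Pd/C, EtOAc) removes both benzylic acetoxy groups and, unavoidably, both benzyl ethers, giving the bisphenol acetonide F3. BnBr/K2CO3, as in step 5, restores the ethers and returns 14.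

Step 1.
- Risk: the catalyst may decay during the long heating so that the sequence stalls after the first allylation, or facial control may erode in the second addition.
- Fallback: it sets out from 4, which is then isolated, and comes back at 6. It keeps the C5–C6 disconnection but moves to the aldehyde oxidation level with a stoichiometric chiral reagent. TESCl/imidazole silylates both oxygens to give the bis(triethylsilyl) ether F4. Swern conditions oxidise the primary triethylsilyl ether directly and selectively to (3S)-3-(triethylsilyloxy)hex-5-enal F5. Brown allylboration with the B-allyldiisopinocampheylborane derived from (+)-α-pinene (Et2O, −78 °C, oxidative work-up) adds under reagent control to give the anti mono(triethylsilyl) ether F6. AcOH/THF/H2O removes the silyl group and returns 6.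

Step 8.
- Risk: orthoester exchange may be unfavourable, because the six-membered orthoester of an anti-diol must twist or carry one side chain axial, and hydrolysis may then revert largely to the diol.
- Fallback: it sets out from 15 and comes back at 17, and it activates one oxygen through tin. Bu2SnO in toluene at reflux with azeotropic removal of water gives the dibutylstannylene acetal F7. One equivalent of AcCl at 0 °C acylates a single tin-bound oxygen, and aqueous work-up gives 17.

Further compounds
F1 | step 6 | 3,5-O-isopropylidene-1,7-bis[4-(benzyloxy)-3-methoxyphenyl]heptane-1,3,5,7-tetraol, C3/C5 arranged as in 7, epimer mixture at C1 and C7 | COc1cc(C(O)C[C@H]2C[C@H](CC(O)c3ccc(OCc4ccccc4)c(OC)c3)OC(C)(C)O2)ccc1OCc1ccccc1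
F2 | step 6 | 1,7-di-O-acetate of F1, C3/C5 arranged as in 7, epimer mixture at C1 and C7 | COc1cc(C(OC(C)=O)C[C@H]2C[C@H](CC(OC(C)=O)c3ccc(OCc4ccccc4)c(OC)c3)OC(C)(C)O2)ccc1OCc1ccccc1
F3 | step 6 | (4S,6S)-4,6-bis[2-(4-hydroxy-3-methoxyphenyl)ethyl]-2,2-dimethyl-1,3-dioxane | COc1cc(CC[C@H]2C[C@H](CCc3ccc(O)c(OC)c3)OC(C)(C)O2)ccc1O
F4 | step 1 | (3S)-1,3-bis(triethylsilyloxy)hex-5-ene | C=CC[C@H](O[Si](CC)(CC)CC)CCO[Si](CC)(CC)CC
F5 | step 1 | (3S)-3-(triethylsilyloxy)hex-5-enal | C=CC[C@H](O[Si](CC)(CC)CC)CC=O
F6 | step 1 | (4S,6S)-6-(triethylsilyloxy)nona-1,8-dien-4-ol | C=CC[C@H](O)C[C@H](CC=C)O[Si](CC)(CC)CC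
F7 | step 8 | (4S,6S)-4,6-bis{2-[4-(benzyloxy)-3-methoxyphenyl]ethyl}-2,2-dibutyl-1,3,2-dioxastanninane | COc1cc(CC[C@H]2C[C@H](CCc3ccc(OCc4ccccc4)c(OC)c3)O[Sn](CCCC)(CCCC)O2)ccc1OCc1ccccc1
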